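Eudesmane numbering: ring A = C1–C5/C10, ring B = C5–C10. Everything rests on cutting ring B at C9–C10 and C5–C6. The step exploits three features: the cis C5–H/C10–CH3 junction, the C8 ketone para to C5, and its 1,5-relation to the C4 oxygen. One chelation-controlled, enantioselective Diels–Alder reaction closes ring B on a preformed ring A. It creates C5 and quaternary C10 in the absolute sense and delivers C8=O as a regiodefined silyl enol ether next to the C7 isopropyl group. Its precursors are flat and achiral: 2-methoxy-5-methyl-1,4-benzoquinone and 3-isopropyl-2-silyloxybutadiene. The folded cis-decalin then dictates C4, C3 and C7.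

Key step: step 3

Assumption: the facial sense of the (S)-BINOL–Ti(IV) catalyst is assigned by analogy with related chelated 2-methoxyquinone cycloadditions. If it proves opposite, (R)-BINOL is used and nothing else changes.

Step 1
Reactants: 1 ethyl 2-acetyl-3-methylbutanoate (ethyl 2-isopropylacetoacetate, racemic)
Product: 3 4-methyl-3-methylidenepentan-2-one (3-isopropylbut-3-en-2-one), via potassium 2-acetyl-3-methylbutanoate 2 (not isolated)
Conditions: KOH, H2O, rt; HCl to pH 7; 37% aq. HCHO, Et2NH, rt → 60 °C
Reagents that add atoms: formaldehyde, C=O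
Why: Saponification followed by a decarboxylative Mannich methylenation (iminium capture at the carboxyl-bearing carbon, then loss of CO2 and Et2NH) should place the methylene group regiospecifically on the isopropyl-bearing carbon, which a direct Mannich reaction of the parent methyl ketone would not guarantee.

Step 2
Reactants: 3 3-isopropylbut-3-en-2-one
Product: 4 3-isopropyl-2-(triisopropylsilyloxy)buta-1,3-diene
Conditions: TIPSOTf, Et3N, CH2Cl2, 0 °C → rt
Reagents that add atoms: triisopropylsilyl triflate, CC(C)[Si](C(C)C)(C(C)C)OS(=O)(=O)C(F)(F)F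
Why: In this soft enolisation with a silyl triflate and an amine only the acetyl CH3 is enolisable, so the cross-conjugated 2-silyloxydiene should form as a single regioisomer.

Step 3
Reactants: 4 3-isopropyl-2-(triisopropylsilyloxy)buta-1,3-diene; 5 2-methoxy-5-methyl-1,4-benzoquinone
Product: 6 (4aR,8aS)-2-methoxy-4a-methyl-7-isopropyl-6-(triisopropylsilyloxy)-4a,5,8,8a-tetrahydronaphthalene-1,4-dione (cis adduct; 5β-H, 10β-CH3)
Conditions: (S)-BINOL (30 mol %), TiCl2(OiPr)2 (30 mol %), 4 Å MS (catalyst preparation), toluene, −40 → 0 °C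
Reagents that add atoms: none
Why: The Ti(IV) binaphtholate should bind 5 as a five-membered chelate through the C4 carbonyl oxygen and the C3 methoxy oxygen, which lowers the LUMO of the C5=C10 bond and makes C10 (β to C4=O) its electrophilic end, so the diene adds in a concerted but asynchronous [4+2] cycloaddition in which C9–C10 leads C5–C6. The closest known reaction type is the BINOL–Ti(IV)-catalysed asymmetric Diels–Alder reaction of 2-methoxy-1,4-benzoquinones with silyloxydienes, and regiocontrol of 2-methoxy-5-methylbenzoquinone cycloadditions by bidentate Lewis acids is likewise known. Ring B is closed by an intermolecular suprafacial–suprafacial six-electron cycloaddition that makes both of its new σ bonds in one operation. C5 and C10 arise together: their cis relation follows from suprafacial addition to the ring double bond, their absolute configuration from the binaphtholate wall that leaves only the later α face of the chelated quinone open, and the diene has no terminal substituent, so endo/exo topology creates no further stereocentre. Site selectivity (C5=C10 over C2=C3) is secured by the methoxy group, which turns C2=C3 into an unreactive vinylogous ester, and regioselectivity by the match of the most nucleophilic diene terminus C9 (the enol ether CH2) with C10, reinforced sterically because the isopropyl-bearing end meets the CH end C5. The angular methyl group blocks aromatisation of the adduct, and the low temperature should prevent epimerisation at C5.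

Step 4
Reactants: 6 cis adduct
Product: 8 4α-acetoxy-3-methoxy-8-(triisopropylsilyloxy)-5βH-eudesma-2,7-dien-1-one (4β-CH3), via bromomagnesium 4α-alkoxide 7 (not isolated)
Conditions: MeMgBr, THF/toluene, −78 °C; then Ac2O, DMAP (cat.), −78 °C → rt
Reagents that add atoms: methylmagnesium bromide, C[Mg]Br; acetic anhydride, CC(=O)OC(C)=O
Why: Chelation-assisted Grignard 1,2-addition should take the C4 ketone (C1=O is a hindered, non-enolisable vinylogous ester) from the convex β face, anti to the axial C9 methylene, which sets C4 (β-CH3, α-O), and the hindered alkoxide is acetylated in the same flask.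

Step 5
Reactants: 8 tertiary acetate
Product: 10 4α-acetoxy-8-(triisopropylsilyloxy)-5βH-eudesma-1,7-dien-3-one, via C1 allylic alcohol 9 (not isolated)
Conditions: NaBH4, CeCl3·7H2O, MeOH, 0 °C; then 1 M HCl, THF, 0 °C, short contact
Reagents that add atoms: water, O
Why: Luche 1,2-reduction of the vinylogous ester spares the acetate, and brief acid then triggers a Stork–Danheiser transposition (ionisation of C1–OH to the methoxy-stabilised allyl cation, hydration at C3, loss of methanol) that deletes the C1 oxygen and unveils the C3 ketone faster than the hindered tetrasubstituted TIPS enol ether is protonated.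

Step 6
Reactants: 10 α-acetoxy enone
Product: 11 4α-acetoxy-8-(triisopropylsilyloxy)-5βH-eudesm-7-en-3-one
Conditions: H2 (1 atm), 10% Pd/C, EtOAc, rt
Reagents that add atoms: none
Why: Heterogeneous catalytic hydrogenation should saturate the disubstituted C1=C2 enone bond while the tetrasubstituted silyl enol ether is too hindered to react, and no stereocentre is formed.

Step 7
Reactants: 11 α-acetoxy ketone
Product: 12 4α-acetoxy-8-(triisopropylsilyloxy)-5βH-eudesm-7-en-3α-ol
Conditions: NaBH4, CeCl3·7H2O, MeOH, −78 °C; aq. NH4Cl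
Reagents that add atoms: none
Why: In the chair that keeps C4–CH3 equatorial, small-hydride reduction by axial attack from the β face, anti to the axial C4–OAc bond (polar Felkin–Anh), should give the equatorial 3α-alcohol and so set C3, while cerium salt and low temperature keep the medium non-basic so that the acetyl group stays on O4.

Step 8
Reactants: 12 3α-alcohol; 13 angelic acid ((Z)-2-methylbut-2-enoic acid)
Product: 15 4α-acetoxy-3α-angeloyloxy-8-(triisopropylsilyloxy)-5βH-eudesm-7-ene, via angelic 2,4,6-trichlorobenzoic anhydride 14 (not isolated)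
Conditions: 13, 2,4,6-Cl3C6H2COCl, Et3N, toluene, rt; then 12, 75 °C
Reagents that add atoms: none
Why: A Yamaguchi-type mixed-anhydride esterification run without nucleophilic catalyst transfers the angeloyl group without Z→E isomerisation, acylates O3 with retention at C3, and works in an almost neutral medium that disfavours acetyl migration.

Step 9
Reactants: 15 angelate silyl enol ether
Product: 16 (3R,4S,5S,7R,10R)-4α-acetoxy-3α-angeloyloxy-5βH,7αH-eudesman-8-one (target)
Conditions: 48% aq. HF, MeCN, 0 °C → rt
Reagents that add atoms: none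
Why: Protodesilylation of the silyl enol ether releases the C8 ketone, and C7 is set under acid-equilibrating conditions, because the 7β-isopropyl group is equatorial in the only chair–chair conformer that avoids the C4–CH3/C10–CH3 syn-diaxial contact, so the target epimer is the thermodynamic one.

Compound list
1 | ethyl 2-acetyl-3-methylbutanoate (racemic) | CCOC(=O)C(C(C)C)C(C)=O | starting material
2 | potassium 2-acetyl-3-methylbutanoate | CC(=O)C(C(C)C)C(=O)[O-].[K+] | intermediate
3 | 4-methyl-3-methylidenepentan-2-one | CC(=O)C(=C)C(C)C | intermediate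
4 | 3-isopropyl-2-(triisopropylsilyloxy)buta-1,3-diene | C=C(O[Si](C(C)C)(C(C)C)C(C)C)C(=C)C(C)C | intermediate
5 | 2-methoxy-5-methyl-1,4-benzoquinone | COC1=CC(=O)C(C)=CC1=O | starting material
6 | (4aR,8aS)-2-methoxy-4a-methyl-7-isopropyl-6-(triisopropylsilyloxy)-4a,5,8,8a-tetrahydronaphthalene-1,4-dione | COC1=CC(=O)[C@]2(C)CC(O[Si](C(C)C)(C(C)C)C(C)C)=C(C(C)C)C[C@@H]2C1=O | intermediate
7 | bromomagnesium 4α-alkoxide (4β-CH3) derived from 6 | COC1=CC(=O)[C@]2(C)CC(O[Si](C(C)C)(C(C)C)C(C)C)=C(C(C)C)C[C@@H]2[C@]1(C)[O-].[Mg+2].[Br-] | intermediate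
8 | 4α-acetoxy-3-methoxy-8-(triisopropylsilyloxy)-5βH-eudesma-2,7-dien-1-one | COC1=CC(=O)[C@]2(C)CC(O[Si](C(C)C)(C(C)C)C(C)C)=C(C(C)C)C[C@@H]2[C@]1(C)OC(C)=O | intermediate
9 | 4α-acetoxy-3-methoxy-8-(triisopropylsilyloxy)-5βH-eudesma-2,7-dien-1-ol (C1 epimers, both converge) | COC1=CC(O)[C@]2(C)CC(O[Si](C(C)C)(C(C)C)C(C)C)=C(C(C)C)C[C@@H]2[C@]1(C)OC(C)=O | intermediate
10 | 4α-acetoxy-8-(triisopropylsilyloxy)-5βH-eudesma-1,7-dien-3-one | O=C1C=C[C@]2(C)CC(O[Si](C(C)C)(C(C)C)C(C)C)=C(C(C)C)C[C@@H]2[C@]1(C)OC(C)=O | intermediate
11 | 4α-acetoxy-8-(triisopropylsilyloxy)-5βH-eudesm-7-en-3-one | O=C1CC[C@]2(C)CC(O[Si](C(C)C)(C(C)C)C(C)C)=C(C(C)C)C[C@@H]2[C@]1(C)OC(C)=O | intermediate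
12 | 4α-acetoxy-8-(triisopropylsilyloxy)-5βH-eudesm-7-en-3α-ol | O[C@@H]1CC[C@]2(C)CC(O[Si](C(C)C)(C(C)C)C(C)C)=C(C(C)C)C[C@@H]2[C@]1(C)OC(C)=O | intermediate
13 | angelic acid, (Z)-2-methylbut-2-enoic acid | C/C=C(/C)C(=O)O | starting material
14 | angelic 2,4,6-trichlorobenzoic anhydride | C/C=C(/C)C(=O)OC(=O)c1c(Cl)cc(Cl)cc1Cl | intermediate
15 | 4α-acetoxy-3α-angeloyloxy-8-(triisopropylsilyloxy)-5βH-eudesm-7-ene | C/C=C(/C)C(=O)O[C@@H]1CC[C@]2(C)CC(O[Si](C(C)C)(C(C)C)C(C)C)=C(C(C)C)C[C@@H]2[C@]1(C)OC(C)=O | intermediate
16 | (3R,4S,5S,7R,10R)-4α-acetoxy-3α-angeloyloxy-5βH,7αH-eudesman-8-one | C/C=C(/C)C(=O)O[C@@H]1CC[C@]2(C)CC(=O)[C@@H](C(C)C)C[C@@H]2[C@]1(C)OC(C)=O | target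

Total step count: 9. Longest linear sequence: 9 (steps 1–9; 5 and 13 enter as purchased materials).

Steps most likely to fail

1. Step 3 (key step).
- What may go wrong: slow cycloaddition at the trisubstituted C5=C10 bond, insufficient discrimination of the two quinone faces by the catalyst, or desilylation of the diene by the titanium chloride before ring closure.
- Fallback (sets out from 5 and 4, comes back at 10): stereocontrol is moved from the catalyst to a covalently bound auxiliary. The methoxy group of 5 is exchanged by acid-catalysed addition–elimination with 8-phenylmenthol of the enantiomeric series that leads to the 5β-H, 10β-CH3 adduct (cat. p-TsOH, toluene, removal of the liberated alcohol) to give 5-methyl-2-(8-phenylmenthyloxy)-1,4-benzoquinone F1. An achiral chelating Lewis acid (SnCl4, CH2Cl2, −78 °C) then promotes the cycloaddition with 4 to the 8-phenylmenthyloxy cis adduct F2. The face is chosen by the aryl ring stacked over the chelated quinone, and any minor diastereomer is removed by chromatography or crystallisation. MeMgBr/Ac2O as in step 4 should give the auxiliary-bearing tertiary acetate F3 and Luche reduction the auxiliary-bearing allylic alcohol F4. The acid transposition of step 5 then expels the auxiliary and gives 10.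

2. Step 4.
- What may go wrong: enolisation of the C4 ketone by the basic Grignard reagent with epimerisation at C5 towards the trans series, poor facial selectivity at C4, or incomplete capture of the hindered alkoxide.
- Fallback (sets out from 6, comes back at 10): C15 is brought in as the CH2 of an epoxide instead of as a hard methyl carbanion. A Corey–Chaykovsky reaction with dimethylsulfonium methylide (Me3SI, KHMDS, THF, −10 °C) on the C4 ketone, again from the convex face, should give the C4 spiro-epoxide F5. Excess LiEt3BH opens it at the CH2 terminus and reduces C1=O in the same flask to the 1,4α-diol F6. Dilute HCl effects the transposition to the 4α-hydroxy enone F7, and Ac2O/DMAP/Et3N on this α-ketol gives 10.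

3. Step 8.
- What may go wrong: migration of the acetyl group from the tertiary O4 to the free O3 before acylation, slow acylation next to the quaternary C4, or Z→E isomerisation of the acyl donor on prolonged heating.
- Fallback (sets out from 11, comes back at 15): the order of the two esterifications is inverted so that no free hydroxyl ever sits beside a migrating acetate. LiAlH4 (THF, −78 → 0 °C) reduces the ketone by axial attack and removes the acetate to give the 3α,4α-diol F8. The mixed anhydride 14 then acylates only the secondary hydroxyl to give the 3α-angelate 4α-alcohol F9. The tertiary hydroxyl is acetylated last (Ac2O, DMAP, Et3N, CH2Cl2, 40 °C) to give 15.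

Further compounds
F1 | step 3 | 5-methyl-2-(8-phenylmenthyloxy)-1,4-benzoquinone (one enantiomer; the auxiliary is drawn without stereodescriptors in F1–F4) | CC(C)(c1ccccc1)C2CCC(C)CC2OC3=CC(=O)C(C)=CC3=O
F2 | step 3 | 8-phenylmenthyloxy cis adduct (5β-H, 10β-CH3) | CC(C)(c5ccccc5)C4CCC(C)CC4OC1=CC(=O)[C@]2(C)CC(O[Si](C(C)C)(C(C)C)C(C)C)=C(C(C)C)C[C@@H]2C1=O
F3 | step 3 | auxiliary-bearing tertiary acetate (4α-OAc, 4β-CH3) | CC(C)(c5ccccc5)C4CCC(C)CC4OC1=CC(=O)[C@]2(C)CC(O[Si](C(C)C)(C(C)C)C(C)C)=C(C(C)C)C[C@@H]2[C@]1(C)OC(C)=O
F4 | step 3 | auxiliary-bearing allylic alcohol (C1 epimers) | CC(C)(c5ccccc5)C4CCC(C)CC4OC1=CC(O)[C@]2(C)CC(O[Si](C(C)C)(C(C)C)C(C)C)=C(C(C)C)C[C@@H]2[C@]1(C)OC(C)=O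
F5 | step 4 | C4 spiro-epoxide (O on the α face, CH2 on the β face) | COC1=CC(=O)[C@]2(C)CC(O[Si](C(C)C)(C(C)C)C(C)C)=C(C(C)C)C[C@@H]2[C@]13OC3
F6 | step 4 | 3-methoxy-8-(triisopropylsilyloxy)-5βH-eudesma-2,7-diene-1,4α-diol (C1 epimers) | COC1=CC(O)[C@]2(C)CC(O[Si](C(C)C)(C(C)C)C(C)C)=C(C(C)C)C[C@@H]2[C@]1(C)O
F7 | step 4 | 4α-hydroxy-8-(triisopropylsilyloxy)-5βH-eudesma-1,7-dien-3-one | O=C1C=C[C@]2(C)CC(O[Si](C(C)C)(C(C)C)C(C)C)=C(C(C)C)C[C@@H]2[C@]1(C)O
F8 | step 8 | 8-(triisopropylsilyloxy)-5βH-eudesm-7-ene-3α,4α-diol | O[C@@H]1CC[C@]2(C)CC(O[Si](C(C)C)(C(C)C)C(C)C)=C(C(C)C)C[C@@H]2[C@]1(C)O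
F9 | step 8 | 3α-angeloyloxy-8-(triisopropylsilyloxy)-5βH-eudesm-7-en-4α-ol | C/C=C(/C)C(=O)O[C@@H]1CC[C@]2(C)CC(O[Si](C(C)C)(C(C)C)C(C)C)=C(C(C)C)C[C@@H]2[C@]1(C)O
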